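**Strategy.** The route rests on disconnecting the pyran ring of the isoflavan at the aryl ether bond O1–C8a and at C3–C4. It exploits the 1,3-relation of C8a and benzylic C4 across C4a of ring A: ring A enters as a 2-fluorobenzoyl chloride, the C4 carbonyl being both the acceptor for C3 and the activator of C8a. In one pot an arylacetaldehyde silyl enol ether (O1–C2=C3) is C-acylated and the enolate oxygen then displaces fluoride to give the isoflavone. Ruthenium-catalysed transfer hydrogenation with dynamic kinetic resolution sets C3; the C4 cation is arylated trans by C6 of C8-blocked (S)-naringenin; hydrogenolysis completes the synthesis.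

Key step: step 7

Remarks: chroman atoms are numbered O1, C2, C3, C4, C4a, C5 to C8, C8a; atoms of the flavanone unit carry a double prime. 4-(Benzyloxy)-2-fluorobenzoic acid and (2S)-naringenin are assumed to be purchasable. Enol ethers 4 and 6 are used as E/Z mixtures (one isomer drawn). The C8'' bromine is a temporary blocking group that is removed in the last step.

**Step 1**
Reactants: 1 2,6-dimethoxyphenol
Product: 2 2-(benzyloxy)-1,3-dimethoxybenzene
Conditions: BnBr, K2CO3, DMF, 60 °C
Reagents that add atoms: benzyl bromide BrCc1ccccc1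
Why: Williamson etherification should mask the future B-ring hydroxyl as a hydrogenolysable benzyl ether.

**Step 2**
Reactants: 2 2-(benzyloxy)-1,3-dimethoxybenzene
Product: 3 3-(benzyloxy)-2,4-dimethoxybenzaldehyde
Conditions: POCl3, DMF, 80 °C; then aq. NaOAc
Reagents that add atoms: N,N-dimethylformamide CN(C)C=O; water O
Why: Vilsmeier–Haack formylation should occur at the position ortho to one methoxy group and para to the other, the doubly activated site of a 1,2,3-trialkoxybenzene, and not at the position meta to both.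

**Step 3**
Reactants: 3 3-(benzyloxy)-2,4-dimethoxybenzaldehyde
Product: 4 2-(benzyloxy)-1,3-dimethoxy-4-(2-methoxyethenyl)benzene (E/Z mixture)
Conditions: Ph3P(Cl)CH2OMe, KOtBu, THF, 0 °C to rt
Reagents that add atoms: (methoxymethyl)triphenylphosphonium chloride COC[P+](c1ccccc1)(c1ccccc1)c1ccccc1.[Cl-]
Why: Wittig methoxymethylenation should homologate the aldehyde by the carbon that becomes C2; the alkene geometry is irrelevant.

**Step 4**
Reactants: 4 2-(benzyloxy)-1,3-dimethoxy-4-(2-methoxyethenyl)benzene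
Product: 5 2-[3-(benzyloxy)-2,4-dimethoxyphenyl]acetaldehyde
Conditions: 2 M HCl, THF, 40 °C
Reagents that add atoms: water O
Why: Acid-catalysed enol ether hydrolysis should release the arylacetaldehyde, whose carbonyl oxygen is the later O1.

**Step 5**
Reactants: 5 2-[3-(benzyloxy)-2,4-dimethoxyphenyl]acetaldehyde
Product: 6 {2-[3-(benzyloxy)-2,4-dimethoxyphenyl]ethenyloxy}trimethylsilane (Z/E mixture)
Conditions: Me3SiCl, Et3N, DMF, 60 °C
Reagents that add atoms: chlorotrimethylsilane C[Si](C)(C)Cl
Why: O-silylation of the readily enolised arylacetaldehyde (silyl enol ether formation) should fix the O1–C2=C3 unit as a carbon nucleophile at C3.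

**Step 6**
Reactants: 7 4-(benzyloxy)-2-fluorobenzoic acid
Product: 8 4-(benzyloxy)-2-fluorobenzoyl chloride
Conditions: (COCl)2, DMF (cat.), CH2Cl2, 0 °C to rt
Reagents that add atoms: oxalyl chloride O=C(Cl)C(Cl)=O
Why: Acid chloride formation through the catalytic Vilsmeier-type chloroiminium should proceed without touching the benzyl ether or the aryl fluoride.

**Step 7**
Reactants: 6 {2-[3-(benzyloxy)-2,4-dimethoxyphenyl]ethenyloxy}trimethylsilane; 8 4-(benzyloxy)-2-fluorobenzoyl chloride
Product: 10 7-(benzyloxy)-3-[3-(benzyloxy)-2,4-dimethoxyphenyl]-4H-chromen-4-one, via chelated enol ketoaldehyde 9 (not isolated)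
Conditions: ZnCl2 (1.2 equiv), CH2Cl2/Et2O, 0 °C to rt; volatiles removed; then K2CO3, DMF, 70 °C (one pot)
Reagents that add atoms: none
Why: ZnCl2 activates acid chloride 8 for Mukaiyama-type C-acylation of silyl enol ether 6 at C3, which forms the C3–C4 bond, releases Me3SiCl and leaves chelated enol 9 with the aroyl group cis to the enol oxygen O1; K2CO3 then gives the enolate, whose oxygen adds to C8a ipso to fluorine (Meisenheimer adduct with the charge taken up by the C4 carbonyl) and fluoride leaves, which forms the O1–C8a bond. The closest known reaction type is the cycloacylation route to chromones and 4-quinolones from 2-halobenzoyl chlorides and enol or enamine nucleophiles. The pyranone ring closes by intramolecular SNAr, a 6-endo-trig addition–elimination counted on the C4a=C8a bond through which the C4 carbonyl accepts the charge. No stereocenter is formed, since C3 stays sp2 and is set in step 8. The step needs C- over O-acylation, which the silyl enol ether and Lewis acid pairing should secure. It also needs substitution at one aromatic carbon only, which is secured because the C–F carbon is the single position activated by the ortho carbonyl and the 7-benzyloxy group is meta to it.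

**Step 8**
Reactants: 10 7-(benzyloxy)-3-[3-(benzyloxy)-2,4-dimethoxyphenyl]-4H-chromen-4-one
Product: 12 (3R,4R)-7-(benzyloxy)-3-[3-(benzyloxy)-2,4-dimethoxyphenyl]-3,4-dihydro-2H-chromen-4-ol, via racemising isoflavanone 11 (not isolated)
Conditions: RuCl[(R,R)-TsDPEN](p-cymene) (3 mol %), HCO2H/Et3N (5:2), EtOAc, 40 °C
Reagents that add atoms: none
Why: Noyori–Ikariya asymmetric transfer hydrogenation run as a cascade: the Ru–H form of the catalyst first reduces the C2=C3 bond, isoflavanone 11 epimerises at C3 through its enol under the amine, and the (R,R) catalyst should reduce only the 3R ketone, anti to the 3-aryl group, to the 4R alcohol (dynamic kinetic resolution), which sets C3 as R with a 3,4-cis relationship.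

**Step 9**
Reactants: 13 (2S)-naringenin
Product: 14 (2S)-5,7-bis(benzyloxy)-2-[4-(benzyloxy)phenyl]-2,3-dihydro-4H-chromen-4-one
Conditions: BnOH (3.5 equiv), PPh3, DIAD, THF, 0 °C to rt
Reagents that add atoms: benzyl alcohol OCc1ccccc1
Why: Mitsunobu etherification should benzylate all three phenols, the chelated 5''-hydroxyl included, under essentially neutral conditions that avoid base-induced ring opening and racemisation at C2''.

**Step 10**
Reactants: 14 (2S)-5,7-bis(benzyloxy)-2-[4-(benzyloxy)phenyl]-2,3-dihydro-4H-chromen-4-one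
Product: 15 (2S)-5,7-bis(benzyloxy)-2-[4-(benzyloxy)phenyl]-8-bromo-2,3-dihydro-4H-chromen-4-one
Conditions: NBS (1.05 equiv), MeCN, 0 °C
Reagents that add atoms: N-bromosuccinimide O=C1CCC(=O)N1Br
Why: Electrophilic aromatic bromination of the 5,7-dialkoxy ring should go to C8'', flanked by one benzyloxy group and the ring oxygen, not to C6'' between two benzyloxy groups, as is usual for per-O-alkylated 5,7-dioxygenated flavonoids.

**Step 11**
Reactants: 15 (2S)-5,7-bis(benzyloxy)-2-[4-(benzyloxy)phenyl]-8-bromo-2,3-dihydro-4H-chromen-4-one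
Product: 16 (2S)-8-bromo-5,7-dihydroxy-2-(4-hydroxyphenyl)-2,3-dihydro-4H-chromen-4-one
Conditions: BCl3, C6HMe5, CH2Cl2, −78 °C
Reagents that add atoms: none
Why: Lewis-acid debenzylation with pentamethylbenzene as benzyl cation scavenger should free the three phenols at low temperature without touching the aryl bromide or the acid-stable C2'' stereocenter.

**Step 12**
Reactants: 12 (3R,4R)-7-(benzyloxy)-3-[3-(benzyloxy)-2,4-dimethoxyphenyl]-3,4-dihydro-2H-chromen-4-ol; 16 (2S)-8-bromo-5,7-dihydroxy-2-(4-hydroxyphenyl)-2,3-dihydro-4H-chromen-4-one (2.5 equiv)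
Product: 18 (2S)-6-{(3R,4S)-7-(benzyloxy)-3-[3-(benzyloxy)-2,4-dimethoxyphenyl]-3,4-dihydro-2H-chromen-4-yl}-8-bromo-5,7-dihydroxy-2-(4-hydroxyphenyl)-2,3-dihydro-4H-chromen-4-one, via C4 benzylic cation 17 (not isolated)
Conditions: TsOH·H2O (10 mol %), HFIP/CH2Cl2 (1:3), −20 to 0 °C
Reagents that add atoms: none
Why: Brønsted-acid SN1 Friedel–Crafts alkylation in HFIP: loss of the C4 hydroxyl as water gives cation 17 stabilised by O1 and the 7-benzyloxy group, and C6'' of 16 (the only free position of its phloroglucinol ring, C8'' carrying bromine) should attack anti to the pseudo-equatorial C3 aryl group, so that C4 becomes S (3,4-trans) while C3 and C2'' are untouched.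

**Step 13**
Reactants: 18 (2S)-6-{(3R,4S)-7-(benzyloxy)-3-[3-(benzyloxy)-2,4-dimethoxyphenyl]-3,4-dihydro-2H-chromen-4-yl}-8-bromo-5,7-dihydroxy-2-(4-hydroxyphenyl)-2,3-dihydro-4H-chromen-4-one
Product: 19 (2S)-5,7-dihydroxy-6-[(3R,4S)-7-hydroxy-3-(3-hydroxy-2,4-dimethoxyphenyl)-3,4-dihydro-2H-chromen-4-yl]-2-(4-hydroxyphenyl)-2,3-dihydro-4H-chromen-4-one
Conditions: H2 (1 atm), 10% Pd/C, NaOAc, EtOAc/MeOH, rt
Reagents that add atoms: none
Why: Catalytic hydrogenolysis should cleave both benzyl ethers and the blocking C8''–Br bond in one operation, with acetate buffering the HBr so that no stereocenter is exposed to strong acid or base.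

**Compound list**

1 | 2,6-dimethoxyphenol | COc1cccc(OC)c1O | starting material
2 | 2-(benzyloxy)-1,3-dimethoxybenzene | COc1cccc(OC)c1OCc1ccccc1 | intermediate
3 | 3-(benzyloxy)-2,4-dimethoxybenzaldehyde | COc1ccc(C=O)c(OC)c1OCc1ccccc1 | intermediate
4 | 2-(benzyloxy)-1,3-dimethoxy-4-(2-methoxyethenyl)benzene (E/Z mixture, E drawn) | CO/C=C/c1ccc(OC)c(OCc2ccccc2)c1OC | intermediate
5 | 2-[3-(benzyloxy)-2,4-dimethoxyphenyl]acetaldehyde | COc1ccc(CC=O)c(OC)c1OCc1ccccc1 | intermediate
6 | {2-[3-(benzyloxy)-2,4-dimethoxyphenyl]ethenyloxy}trimethylsilane (Z/E mixture, Z drawn) | C[Si](C)(C)O/C=C\c1ccc(OC)c(OCc2ccccc2)c1OC | intermediate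
7 | 4-(benzyloxy)-2-fluorobenzoic acid | OC(=O)c1ccc(OCc2ccccc2)cc1F | starting material
8 | 4-(benzyloxy)-2-fluorobenzoyl chloride | ClC(=O)c1ccc(OCc2ccccc2)cc1F | intermediate
9 | (Z)-2-[3-(benzyloxy)-2,4-dimethoxyphenyl]-1-[4-(benzyloxy)-2-fluorophenyl]-3-hydroxyprop-2-en-1-one, the chelated enol of the ketoaldehyde (not isolated) | O/C=C(\C(=O)c1ccc(OCc2ccccc2)cc1F)c1ccc(OC)c(OCc2ccccc2)c1OC | intermediate
10 | 7-(benzyloxy)-3-[3-(benzyloxy)-2,4-dimethoxyphenyl]-4H-chromen-4-one | O=c1c(-c2ccc(OC)c(OCc3ccccc3)c2OC)coc2cc(OCc3ccccc3)ccc12 | intermediate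
11 | 7-(benzyloxy)-3-[3-(benzyloxy)-2,4-dimethoxyphenyl]-2,3-dihydro-4H-chromen-4-one, racemic and configurationally labile at C3 (not isolated) | O=C1C(c2ccc(OC)c(OCc3ccccc3)c2OC)COc2cc(OCc3ccccc3)ccc12 | intermediate
12 | (3R,4R)-7-(benzyloxy)-3-[3-(benzyloxy)-2,4-dimethoxyphenyl]-3,4-dihydro-2H-chromen-4-ol (cis) | COc1ccc([C@@H]2COc3cc(OCc4ccccc4)ccc3[C@@H]2O)c(OC)c1OCc1ccccc1 | intermediate
13 | (2S)-naringenin, (2S)-5,7-dihydroxy-2-(4-hydroxyphenyl)-2,3-dihydro-4H-chromen-4-one | O=C1C[C@@H](c2ccc(O)cc2)Oc2cc(O)cc(O)c12 | starting material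
14 | (2S)-5,7-bis(benzyloxy)-2-[4-(benzyloxy)phenyl]-2,3-dihydro-4H-chromen-4-one | O=C1C[C@@H](c2ccc(OCc3ccccc3)cc2)Oc2cc(OCc3ccccc3)cc(OCc3ccccc3)c12 | intermediate
15 | (2S)-5,7-bis(benzyloxy)-2-[4-(benzyloxy)phenyl]-8-bromo-2,3-dihydro-4H-chromen-4-one | O=C1C[C@@H](c2ccc(OCc3ccccc3)cc2)Oc2c(Br)c(OCc3ccccc3)cc(OCc3ccccc3)c12 | intermediate
16 | (2S)-8-bromo-5,7-dihydroxy-2-(4-hydroxyphenyl)-2,3-dihydro-4H-chromen-4-one | O=C1C[C@@H](c2ccc(O)cc2)Oc2c(Br)c(O)cc(O)c12 | intermediate
17 | (3R)-7-(benzyloxy)-3-[3-(benzyloxy)-2,4-dimethoxyphenyl]-3,4-dihydro-2H-chromen-4-ylium, the C4 benzylic cation (not isolated) | COc1ccc([C@@H]2COc3cc(OCc4ccccc4)ccc3[CH+]2)c(OC)c1OCc1ccccc1 | intermediate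
18 | (2S)-6-{(3R,4S)-7-(benzyloxy)-3-[3-(benzyloxy)-2,4-dimethoxyphenyl]-3,4-dihydro-2H-chromen-4-yl}-8-bromo-5,7-dihydroxy-2-(4-hydroxyphenyl)-2,3-dihydro-4H-chromen-4-one | COc1ccc([C@@H]2COc3cc(OCc4ccccc4)ccc3[C@H]2c2c(O)c(Br)c3c(c2O)C(=O)C[C@@H](c2ccc(O)cc2)O3)c(OC)c1OCc1ccccc1 | intermediate
19 | (2S)-5,7-dihydroxy-6-[(3R,4S)-7-hydroxy-3-(3-hydroxy-2,4-dimethoxyphenyl)-3,4-dihydro-2H-chromen-4-yl]-2-(4-hydroxyphenyl)-2,3-dihydro-4H-chromen-4-one (CNP0267463.1) | COc1ccc([C@@H]2COc3cc(O)ccc3[C@H]2c2c(O)cc3c(c2O)C(=O)C[C@@H](c2ccc(O)cc2)O3)c(OC)c1O | target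

**Step count.** Total: 13 steps. Longest linear sequence: 9 steps (steps 1–5, 7, 8, 12, 13).

**Steps most likely to fail**

1. Step 12 (Friedel–Crafts coupling). The cation may lose the C3 proton to give the isoflav-3-ene and be re-protonated, which would erode the C3 configuration. Attack by the hindered, bromine-deactivated C6'' position may be slow, and ring A of a second molecule of 12 may be alkylated instead. The fallback sets out from 12. ZnI2-catalysed exchange of the C4 hydroxyl with 4-methylbenzenethiol in CH2Cl2 at −20 °C should capture the cation quickly as the trans thioether (3R,4S)-7-(benzyloxy)-3-[3-(benzyloxy)-2,4-dimethoxyphenyl]-4-[(4-methylphenyl)sulfanyl]-3,4-dihydro-2H-chromene F1. F1 is then activated with the thiophile AgOTf in CH2Cl2/THF at −78 °C in the presence of 16 and of 2,6-di-tert-butyl-4-methylpyridine as acid scavenger, so that no free strong acid is present, and the sequence comes back to the route at 18.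

2. Step 7 (key step). O-acylation of the enol ether or premature desilylation may compete with C-acylation, and the ring closure may be sluggish because the 7-benzyloxy group weakens carbonyl activation. The fallback sets out from 5. Condensation with morpholine (toluene, molecular sieves) should give the enamine (E)-4-{2-[3-(benzyloxy)-2,4-dimethoxyphenyl]ethenyl}morpholine F2, and enamines are acylated at carbon reliably. Treatment with 8 and Et3N should give the enaminone (E)-2-[3-(benzyloxy)-2,4-dimethoxyphenyl]-1-[4-(benzyloxy)-2-fluorophenyl]-3-(morpholin-4-yl)prop-2-en-1-one F3. Dilute HCl then hydrolyses F3 to 9, and K2CO3 in DMF closes the ring by fluoride displacement, so the sequence comes back to the route at 10.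

3. Step 8 (transfer hydrogenation cascade). Hydride transfer from ruthenium to the chromone C2=C3 bond may be slow, so that the cascade stalls at the isoflavone or gives incomplete dynamic resolution. The fallback sets out from 10. Conjugate reduction with LiBH(s-Bu)3 in THF at −78 °C, then H2O, should give racemic isoflavanone 11, which is isolated. Transfer hydrogenation of this ketone with RuCl[(R,R)-TsDPEN](p-cymene), HCO2H/Et3N and DBU as epimerising base, under dynamic kinetic resolution, comes back to the route at 12.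

**Further compounds**

F1 | step 12 | (3R,4S)-7-(benzyloxy)-3-[3-(benzyloxy)-2,4-dimethoxyphenyl]-4-[(4-methylphenyl)sulfanyl]-3,4-dihydro-2H-chromene | COc1ccc([C@@H]2COc3cc(OCc4ccccc4)ccc3[C@H]2Sc2ccc(C)cc2)c(OC)c1OCc1ccccc1
F2 | step 7 | (E)-4-{2-[3-(benzyloxy)-2,4-dimethoxyphenyl]ethenyl}morpholine | COc1ccc(/C=C/N2CCOCC2)c(OC)c1OCc1ccccc1
F3 | step 7 | (E)-2-[3-(benzyloxy)-2,4-dimethoxyphenyl]-1-[4-(benzyloxy)-2-fluorophenyl]-3-(morpholin-4-yl)prop-2-en-1-one | COc1ccc(/C(=C\N2CCOCC2)C(=O)c2ccc(OCc3ccccc3)cc2F)c(OC)c1OCc1ccccc1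
F0 | step 8 | none | none
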